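# Target (25): design of a total synthesis through a carbonyl ylide cycloaddition

## The problem

The target (25) is a carotane: cyclopentane ring A (C1 fusion carbon with methyl, C2, C3, C4 with hydroxyl and isopropyl, C5 fusion CH) is trans-fused to cycloheptane ring B (C5, C6 with the angelate, C7, C8 with methyl, C9, C10 with hydroxyl, C1), and C8–C9 carries an epoxide. Taking β as the face of the C1 methyl group, 4-OH is β, while 5-H, the C6 ester oxygen, the epoxide and 10-OH are all α; there are seven stereocentres (C1, C4, C5, C6, C8, C9, C10) and a (Z)-configured ester. The quaternary C1 has no neighbour that could induce it and must come from an enantioselective catalyst. Once set, it can direct C5 (trans arms on the five-membered ring), C5 can direct C4, and the pseudo-axial C1 methyl decides from which face ring B is assembled. The oxygens at C6 and C10 lie on the α-face, the face that external reagents reach most easily, so each needs a corrective element. An oxygen that arrives at C6 while carbon is added from the α-face ends up β and must be inverted, and hydride must reach C10 from the hindered β-face under reagent control. The epoxide can then be placed by the C10 hydroxyl. The angelate (Z to E isomerisation, loss as a δ-acyloxy enone under base), the tertiary C4 carbinol next to isopropyl (acid-induced dehydration) and the epoxy alcohol (acid opening, base-induced epoxide migration) will not survive rough treatment and must appear late. The feature that makes a short ring-B construction possible is that C6 and C9 both carry oxygen, are 1,4-related across C7–C8, and C10 next to C9 is at the carbonyl level. Joining the two oxygens into one gives an 8-oxabicyclo[3.2.1]octan-2-one, the signature of a carbonyl ylide cycloaddition.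

## Retrosynthesis

**Epoxide last (25 ⇒ 24).** The two C–O bonds of the epoxide are cut first, leading to allylic alcohol 24. The C10 hydroxyl is syn to the epoxide and can deliver the oxygen, so no other control element is needed, and the most fragile function of 25 is then made in the last step with no protecting group left to remove. The forward reaction must be syn-selective and must leave the electron-poor angelate alkene alone.

**C10 carbinol and silyl ether (24 ⇒ 23 ⇒ 22).** Removing the C4 silyl group before the epoxide exists keeps fluoride and acid away from it. The C10–H bond is then cut, giving enone 22. The enone is the natural precursor because its C8=C9 bond is the one to be epoxidised, and the ketone is what the ring-forming step leaves at C10. Hydride must arrive syn to the C1 methyl, so the forward step is an oxazaborolidine-controlled 1,2-reduction, not a substrate-controlled one.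

**C8=C9 from a β-methoxy ketone (22 ⇒ 21).** The double bond is traced to methoxy ketone 21, which loses methanol. An sp3 C8 carrying methyl and a leaving group is exactly what an enol ether dipolarophile delivers. Keeping it until the ester is in place means that C7–H is not acidified by an enone while C6 undergoes substitution. The C10 ketone can enolise only toward C9, so the regiochemistry of the elimination is fixed.

**C6–O bond with inversion (21 ⇒ 19 + 20).** The ester C–O bond is cut with inversion, giving 6β-alcohol 19 and angelic acid (20). Oxidation to the C6 ketone and reduction was considered and rejected: hydride would again enter anti to the C1 methyl and return the β-alcohol. A substitution enters from the open α-face while the leaving group departs from the crowded β-face. The Mitsunobu reaction also forms the ester without activating the acyl group, which protects the (Z)-geometry.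

**Reconnection of the ether bridge (19 ⇒ 18).** The C6 hydroxyl and the C9–H of 19 are joined to the C6–O–C9 bridge of oxabicycle 18. In the forward sense this is reductive cleavage of a C–O bond α to a ketone by SmI2, which keeps the oxygen on C6 and leaves C9 as a methylene ready for the later elimination.

**Key disconnection (18 ⇒ 15 + 16 via 17).** C6–C7 and C8–C9 are cut together, and behind them the O–C9 bond of carbonyl ylide 17, back to diazo keto aldehyde 15 and 2-methoxypropene (16). Cutting C9–C10 or C1–C10 instead would require a medium-ring closure next to the quaternary centre. This cut makes ring B from a cyclopentane with only three stereocentres and supplies C7, C8 and the C8 methyl from a commodity alkene. The forward step must bond the CH2 of the enol ether to C6 and add anti to the C1 methyl.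

**Aldehyde unveiled last (15 ⇒ 14 ⇒ 13).** The C6 aldehyde is epimerisable at C5 and incompatible with the base used for diazo transfer. It is therefore carried as a primary triethylsilyl ether and released only after the diazo ketone is in place. The tertiary triethylsilyl ether at C4 is far more hindered and must survive the buffered fluoride.

**Diazo ketone from a masked acetyl group (13 ⇒ 11 ⇒ 10 ⇒ 9).** The diazo group is introduced by deacylative diazo transfer onto methyl ketone 11, which has only one enolisable side. Ketone 11 is traced through dihydroxysilane 10 to the 1-silylvinyl group of 9 by dihydroxylation and Peterson elimination. The alternative, cleaving the alkene to the C10 acid and acylating diazomethane, needs acid-mediated protodesilylation first, and neither the silyl ethers nor the tertiary carbinol would tolerate it. In the route chosen both C9 and C10 come from the alkyne and no step is acidic.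

**Isopropyl carbinol (9 ⇒ 8 ⇒ 7).** The C4–isopropyl bond is cut to ketone 7. The adjacent C5 substituent should steer the organocerium reagent to the α-face, giving the 4β-carbinol, which is then silylated so that it cannot intercept the carbenoid.

**Ring A from three components (7 ⇒ 6 ⇒ 1 + 2 + 3 via 4 and 5).** C1–C10 and C5–C6 are cut. Hydroalumination of ethynyltrimethylsilane (1) gives alane 4, its catalytic enantioselective conjugate addition to 3-methylcyclopent-2-en-1-one (2) sets C1, and the resulting enolate 5 is trapped with formaldehyde (3) anti to the new group to set C5. One operation thus reaches 6 with both arms in place from three commercial materials.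

## Roads not taken

**Alternative 1:** The cut is the same pair of bonds at ring A, C1–C10 and C5–C6, but the enolate formed from alane 4 and enone 2 is trapped with (Z)-4-iodo-3-methylbut-3-enal (A2) instead of formaldehyde. This gives aldol A1, in which C6 to C9 and the C8 methyl are already attached and no ring is closed. Ring B would then be closed through C9–C10, for example by CrCl2/NiCl2-mediated addition of the alkenyl iodide to a C10 aldehyde.
- Merits: A1 contains every carbon of the target skeleton after one step. The C6 carbinol could be set directly with the natural configuration, so no inversion is needed, the C8=C9 geometry is preset, and no diazo compound is used. In convergence and at C6 this road is better than the chosen one.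
- Weak points: A2 is a β,γ-unsaturated aldehyde that enolises and conjugates easily. The facial selectivity of an aluminium enolate toward it at C6 cannot be predicted with confidence. The unprotected β-hydroxy ketone A1 must survive isopropyl addition. The silylvinyl group must be cleaved to the C10 aldehyde in the presence of a second alkene. The seven-membered ring must then be closed next to the quaternary C1, with the C10 configuration left to the cyclisation.
- Comparison: the chosen plan has more steps and an inversion at C6. Against this it offers a ring closure whose first bond (oxygen to carbenoid) is intramolecular and fast, and a C10 carbinol set in a separate step whose reagent can be changed.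

**Alternative 2:** The cut is C7–C8 and C1–C10. A rhodium vinylcarbenoid from diazo ester A5, generated with Rh2(DOSP)4, would cyclopropanate the ethoxyvinyl group of cyclopentenyl diene A4. Cope rearrangement of the cis-divinylcyclopropane would close ring B and give bicyclic diene ester A3.
- Merits: ring B, the quaternary C1 and the C10 oxygen arise in one catalytic asymmetric step. The C10 configuration is the centre the chosen plan finds hardest, and here the boat transition state of the rearrangement would fix it. In this respect the road is better.
- Weak points: the rearrangement must form the quaternary centre from a tetrasubstituted ring alkene. C8 carries an ester that must be reduced to a methyl group over several steps. C5 is sp2 in A3, so the trans ring fusion must be created later, by protonation or reduction next to a C6 carbonyl, where the cis-fused hydroazulene is often the more stable. The C4 isopropyl carbinol must be added late to a ketone that is then flanked by an epimerisable centre.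
- Comparison: the chosen plan fixes the trans relationship of C1 and C5 in its first step and carries C4, the C8 methyl and the correct oxidation pattern of ring B through the key step. This offsets the single-step C10 control of A3.

**Alternative 3:** The cut is C1–C5, made by a semipinacol shift. In the cis-decalin hydroxy mesylate A6, derived from the Wieland–Miescher ketone, the C6 alkoxide would expel the C5 mesylate while C1 migrates from C6 to C5, contracting one ring and expanding the other to give trans-fused hydroxy ketone A7.
- Merits: the starting decalin is available in enantioenriched form, the migration is stereospecific, and there is no diazo chemistry or metal carbenoid. In robustness of the individual reaction types this road is at least as good.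
- Weak points: A6 needs five stereocentres and a differentiated triol pattern before the key step. A7 still lacks the C8=C9 unsaturation and has a C6 ketone whose reduction from the hindered face poses the same problem as C10, so a second stereochemical correction is added and none is removed.
- Comparison: the chosen plan is shorter to the bicyclic core and obtains the C6 oxygen, the C10 carbonyl and the latent C8=C9 bond from one step.

Key step: step 10

## Route

Remarks on the chemistry (assumptions):
- Atom numbers C1–C10 and the α/β descriptors are those defined in "The problem".
- L* is a chiral, sulfonate-bearing N-aryl imidazolinium salt (carbene precursor) used with Ag2O and Cu(OTf)2; the enantiomer is chosen that gives the (S)-configured quaternary carbon of 6.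
- C8 of 18, 19 and 21 is drawn with the methoxy group on the side of the ether bridge. It is probably formed as a mixture and is erased in step 13, so either epimer serves.
- The silyl-bearing carbinol carbon of 10 is formed as a mixture and is erased in step 6.
- In step 14 the (S)-catalyst is chosen on the premise that the fully substituted C1 side is the large group of the ketone.

Step 1
Reactants: 1 ethynyltrimethylsilane; 2 3-methylcyclopent-2-en-1-one; 3 formaldehyde (monomeric, from cracked paraformaldehyde)
Product: 6 (2S,3S)-2-(hydroxymethyl)-3-methyl-3-[1-(trimethylsilyl)ethenyl]cyclopentan-1-one, via vinylalane 4 (not isolated), via aluminium enolate 5 (not isolated)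
Conditions: 1, iBu2AlH, hexanes/THF, 55 °C; then 2, Cu(OTf)2 (5 mol%), L*/Ag2O (5 mol%), THF, −78 °C; then CH2O in THF, −78 → −40 °C; aq. Rochelle salt
Reagents that add atoms: none
Why: Hydroalumination places aluminium on the silicon-bearing carbon, and the chiral carbene–copper catalyst transfers the 1-silylvinyl group to the β-carbon of the enone (catalytic enantioselective conjugate addition), which sets the quaternary C1. The regiodefined aluminium enolate then adds to formaldehyde (aldol) anti to the bulky silylvinyl group, so the C6 arm on C5 is trans to the C10 arm.

Step 2
Reactants: 6 (2S,3S)-2-(hydroxymethyl)-3-methyl-3-[1-(trimethylsilyl)ethenyl]cyclopentan-1-one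
Product: 7 (2S,3S)-3-methyl-2-{[(triethylsilyl)oxy]methyl}-3-[1-(trimethylsilyl)ethenyl]cyclopentan-1-one
Conditions: TESCl, imidazole, CH2Cl2, 0 °C
Reagents that add atoms: chlorotriethylsilane, CC[Si](Cl)(CC)CC
Why: Standard silylation of a primary alcohol; it blocks retro-aldol cleavage and dehydration of the β-hydroxy ketone before the organometallic step.

Step 3
Reactants: 7 (2S,3S)-3-methyl-2-{[(triethylsilyl)oxy]methyl}-3-[1-(trimethylsilyl)ethenyl]cyclopentan-1-one
Product: 8 (1R,2S,3S)-3-methyl-1-(propan-2-yl)-2-{[(triethylsilyl)oxy]methyl}-3-[1-(trimethylsilyl)ethenyl]cyclopentan-1-ol
Conditions: iPrMgCl, CeCl3, THF, −78 °C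
Reagents that add atoms: isopropylmagnesium chloride, CC(C)[Mg]Cl
Why: The organocerium reagent adds 1,2 without enolisation or β-hydride reduction. It should attack the ketone anti to the adjacent C5 substituent (α-face), which gives the 4β-carbinol with isopropyl α.

Step 4
Reactants: 8 (1R,2S,3S)-3-methyl-1-(propan-2-yl)-2-{[(triethylsilyl)oxy]methyl}-3-[1-(trimethylsilyl)ethenyl]cyclopentan-1-ol
Product: 9 bis(triethylsilyl) ether of 8 (tertiary C4–OTES and primary C6–OTES; ring configuration unchanged)
Conditions: TESOTf, 2,6-lutidine, CH2Cl2, −78 → 0 °C
Reagents that add atoms: triethylsilyl trifluoromethanesulfonate, CC[Si](CC)(CC)OS(=O)(=O)C(F)(F)F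
Why: Silyl triflate silylation of a hindered tertiary alcohol; the ether keeps the C4 oxygen from O–H insertion at the carbenoid stage and is hindered enough to outlast the primary one.

Step 5
Reactants: 9 bis(triethylsilyl) ether of 8
Product: 10 α,β-dihydroxysilane: the 1-(trimethylsilyl)ethane-1,2-diol formed from the silylvinyl group of 9 (mixture at the silyl-bearing carbon)
Conditions: OsO4 (5 mol%), NMO, acetone/H2O, rt
Reagents that add atoms: osmium tetroxide, O=[Os](=O)(=O)=O; N-methylmorpholine N-oxide (terminal oxidant that replenishes the oxygen), C[N+]1([O-])CCOCC1
Why: Catalytic osmium dihydroxylation of the only alkene under neutral conditions that the silyl ethers tolerate; vinylsilanes are known substrates and the new carbinol centre is inconsequential.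

Step 6
Reactants: 10 α,β-dihydroxysilane
Product: 11 methyl ketone: C1 of ring A carries methyl (β) and acetyl (α); C4–OTES and C6–OTES as in 9
Conditions: KH, THF, 0 °C → rt; aq. NH4Cl
Reagents that add atoms: none
Why: Peterson elimination: the potassium alkoxide on the CH2 carbon and the silicon on the neighbouring carbon leave together as silanolate (syn elimination). The enolate of the methyl ketone that remains is protonated on work-up, so the vinylsilane serves as a masked acetyl group without any acid.

Step 7
Reactants: 11 methyl ketone
Product: 13 diazo ketone: the acetyl group of 11 converted into diazoacetyl with both triethylsilyl ethers intact, via trifluoroacetyl ketone 12 (not isolated)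
Conditions: LiHMDS, THF, −78 °C; CF3CO2CH2CF3; then MsN3, Et3N, H2O, MeCN, rt
Reagents that add atoms: methanesulfonyl azide, CS(=O)(=O)N=[N+]=[N-]
Why: Deacylative (Regitz-type) diazo transfer: the only possible enolate is trifluoroacetylated, and the activated methylene then accepts the diazo group from the sulfonyl azide with loss of the trifluoroacetyl group as its sulfonamide.

Step 8
Reactants: 13 diazo ketone with two triethylsilyl ethers
Product: 14 diazo ketone with free primary C6 hydroxyl and tertiary C4–OTES
Conditions: TBAF/AcOH (1:1), THF, 0 °C
Reagents that add atoms: none
Why: Buffered fluoride removes the unhindered primary triethylsilyl group much faster than the tertiary one flanked by isopropyl; the diazo ketone is stable to these nearly neutral conditions.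

Step 9
Reactants: 14 diazo ketone with free primary C6 hydroxyl
Product: 15 diazo keto aldehyde: ring A with C1 methyl (β) and diazoacetyl (α); C4 triethylsilyloxy (β) and isopropyl (α); C5 formyl (β)
Conditions: Dess–Martin periodinane, NaHCO3, CH2Cl2, 0 °C → rt
Reagents that add atoms: none
Why: Buffered Dess–Martin oxidation is neutral and spares the diazo ketone and the silyl ether; the aldehyde is used at once because C5–H is epimerisable.

Step 10
Reactants: 15 diazo keto aldehyde; 16 2-methoxypropene
Product: 18 oxabicycle 6β,9β-epoxy-8β-methoxy-4β-(triethylsilyloxy)carotan-10-one, via carbonyl ylide 17 (not isolated)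
Conditions: Rh2(OAc)4 (2 mol%), 16 (20 equiv), CH2Cl2, rt, slow addition of 15
Reagents that add atoms: none
Why: Rh2(OAc)4 extrudes N2 from the diazo ketone, and the electrophilic rhodium carbenoid at C9 is attacked by a lone pair of the C6 aldehyde oxygen; this closes the six-membered ring C9–C10–C1–C5–C6–O of carbonyl ylide 17 (intramolecular O–C bond formation onto the carbenoid, for which the trans arms on C1 and C5 span exactly this ring). The ylide then adds 2-methoxypropene in a concerted, asynchronous (3+2) cycloaddition, suprafacial on both partners, which forms C6–C7 and C8–C9 and so closes the tetrahydrofuran ring and with it the seven-membered carbocycle under the C6–O–C9 bridge. The closest known reaction type is the rhodium-catalysed cyclisation–cycloaddition of δ-oxo-α-diazo ketones with enol ethers. Regiochemistry follows the polarity of the dipole: C6 is the oxocarbenium-like terminus and C9, next to the C10 ketone, the enolate-like one, so the nucleophilic CH2 of the enol ether bonds to C6 and the methoxy-bearing carbon to C9. C6 and C9 are set together by the face of approach: the pseudo-axial C1 methyl is 1,3-related to both reacting termini on the β-face, so the alkene should add from the α-face, which leaves the bridge oxygen β at both carbons. C8 is set by the exo or endo placement of the methoxy group; this is not controlled and does not matter, because the centre is erased in step 13. The step needs chemoselectivity for ylide formation and capture over C–H insertion, cyclopropanation of the enol ether, 1,4-proton shift from C5 and ylide dimerisation; the six-membered geometry, the nucleophilic aldehyde oxygen, slow addition of 15 and the large excess of 16 are what secure it.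

Step 11
Reactants: 18 oxabicycle
Product: 19 6β-hydroxy-8β-methoxy-4β-(triethylsilyloxy)carotan-10-one
Conditions: SmI2 (2.5 equiv), THF/MeOH, −78 °C
Reagents that add atoms: none
Why: Reductive cleavage of an α-alkoxy ketone: the ketyl expels the C9–O bond, which lies out of the carbonyl plane in the bicycle, and the trivalent samarium enolate is protonated by methanol at −78 °C before it can lose methoxide. The oxygen stays on C6 as the 6β-alcohol.

Step 12
Reactants: 19 6β-hydroxy-8β-methoxy-4β-(triethylsilyloxy)carotan-10-one; 20 angelic acid
Product: 21 6α-angeloyloxy-8β-methoxy-4β-(triethylsilyloxy)carotan-10-one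
Conditions: PPh3, DIAD, toluene, 0 °C → rt
Reagents that add atoms: none
Why: Mitsunobu esterification with SN2 inversion: the alkoxyphosphonium group leaves from the β-face, where it is syn to the C1 methyl, and the carboxylate enters from the open α-face. The acyl group is never activated, so the (Z)-geometry is kept, and C8 is still sp3, so C7–H is not acidified toward elimination.

Step 13
Reactants: 21 6α-angeloyloxy-8β-methoxy-4β-(triethylsilyloxy)carotan-10-one
Product: 22 6α-angeloyloxy-4β-(triethylsilyloxy)carot-8-en-10-one
Conditions: CSA (cat.), 5 Å MS, CH2Cl2, 0 °C → rt
Reagents that add atoms: none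
Why: Acid-catalysed β-elimination: the C10 ketone can enolise only toward C9, and the enol expels the tertiary methoxy group as methanol to give the conjugated trisubstituted enone. Acid is used instead of base because base would also remove the C6 ester by vinylogous elimination.

Step 14
Reactants: 22 6α-angeloyloxy-4β-(triethylsilyloxy)carot-8-en-10-one
Product: 23 6α-angeloyloxy-4β-(triethylsilyloxy)carot-8-en-10α-ol
Conditions: (S)-2-methyl-CBS-oxazaborolidine, catecholborane, toluene, −78 °C
Reagents that add atoms: none
Why: CBS reduction: the catalyst should bind the carbonyl lone pair on the side of the small alkenyl CH (C9) and deliver hydride to the β-face, giving the (10R) α-alcohol against the steric bias of the C1 methyl. Catecholborane at low temperature reduces the s-trans enone 1,2 and leaves the ester alone.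

Step 15
Reactants: 23 6α-angeloyloxy-4β-(triethylsilyloxy)carot-8-en-10α-ol
Product: 24 6α-angeloyloxycarot-8-ene-4β,10α-diol
Conditions: HF·pyridine, pyridine, THF, 0 °C → rt
Reagents that add atoms: none
Why: Buffered HF·pyridine cleaves the hindered tertiary silyl ether without touching the ester or the allylic alcohol; it is done here so that the epoxide is never exposed to fluoride or acid.

Step 16
Reactants: 24 6α-angeloyloxycarot-8-ene-4β,10α-diol
Product: 25 6α-angeloyloxy-8α,9α-epoxycarotane-4β,10α-diol
Conditions: VO(acac)2 (cat.), tBuOOH, CH2Cl2, 0 °C → rt
Reagents that add atoms: tert-butyl hydroperoxide, CC(C)(C)OO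
Why: Hydroxyl-directed epoxidation: the pentavalent vanadium alkoxide of the C10 hydroxyl delivers the peroxide oxygen to the syn (α) face of the C8=C9 bond. The electron-poor angelate alkene and the non-allylic C4 hydroxyl do not react.

## Compound list

1 | ethynyltrimethylsilane | C#C[Si](C)(C)C | starting material
2 | 3-methylcyclopent-2-en-1-one | CC1=CC(=O)CC1 | starting material
3 | formaldehyde | C=O | starting material
4 | [1-(trimethylsilyl)ethenyl]bis(2-methylpropyl)alumane | C=C([Si](C)(C)C)[Al](CC(C)C)CC(C)C | intermediate (not isolated)
5 | diisobutylaluminium enolate of (S)-3-methyl-3-[1-(trimethylsilyl)ethenyl]cyclopentanone | CC(C)C[Al](CC(C)C)OC1=C[C@@](C)(C(=C)[Si](C)(C)C)CC1 | intermediate (not isolated)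
6 | (2S,3S)-2-(hydroxymethyl)-3-methyl-3-[1-(trimethylsilyl)ethenyl]cyclopentan-1-one | OC[C@H]1C(=O)CC[C@]1(C)C(=C)[Si](C)(C)C | intermediate
7 | (2S,3S)-3-methyl-2-{[(triethylsilyl)oxy]methyl}-3-[1-(trimethylsilyl)ethenyl]cyclopentan-1-one | CC[Si](CC)(CC)OC[C@H]1C(=O)CC[C@]1(C)C(=C)[Si](C)(C)C | intermediate
8 | (1R,2S,3S)-3-methyl-1-(propan-2-yl)-2-{[(triethylsilyl)oxy]methyl}-3-[1-(trimethylsilyl)ethenyl]cyclopentan-1-ol | CC[Si](CC)(CC)OC[C@H]1[C@](O)(C(C)C)CC[C@]1(C)C(=C)[Si](C)(C)C | intermediate
9 | bis(triethylsilyl) ether of 8 | CC[Si](CC)(CC)OC[C@H]1[C@](O[Si](CC)(CC)CC)(C(C)C)CC[C@]1(C)C(=C)[Si](C)(C)C | intermediate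
10 | α,β-dihydroxysilane from 9 (mixture at the silyl-bearing carbon) | CC[Si](CC)(CC)OC[C@H]1[C@](O[Si](CC)(CC)CC)(C(C)C)CC[C@]1(C)C(O)(CO)[Si](C)(C)C | intermediate
11 | methyl ketone (acetyl on C1) | CC[Si](CC)(CC)OC[C@H]1[C@](O[Si](CC)(CC)CC)(C(C)C)CC[C@]1(C)C(C)=O | intermediate
12 | trifluoroacetyl ketone (4,4,4-trifluorobutane-1,3-dione on C1) | CC[Si](CC)(CC)OC[C@H]1[C@](O[Si](CC)(CC)CC)(C(C)C)CC[C@]1(C)C(=O)CC(=O)C(F)(F)F | intermediate (not isolated)
13 | diazo ketone, bis(triethylsilyl) ether | CC[Si](CC)(CC)OC[C@H]1[C@](O[Si](CC)(CC)CC)(C(C)C)CC[C@]1(C)C(=O)C=[N+]=[N-] | intermediate
14 | diazo ketone, primary alcohol | OC[C@H]1[C@](O[Si](CC)(CC)CC)(C(C)C)CC[C@]1(C)C(=O)C=[N+]=[N-] | intermediate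
15 | diazo keto aldehyde | O=C[C@H]1[C@](O[Si](CC)(CC)CC)(C(C)C)CC[C@]1(C)C(=O)C=[N+]=[N-] | intermediate
16 | 2-methoxypropene | COC(C)=C | starting material
17 | six-membered carbonyl ylide | O=C1[CH-][O+]=C[C@H]2[C@](O[Si](CC)(CC)CC)(C(C)C)CC[C@]12C | intermediate (not isolated)
18 | 6β,9β-epoxy-8β-methoxy-4β-(triethylsilyloxy)carotan-10-one | CO[C@@]1(C)C[C@H]2O[C@@H]1C(=O)[C@@]3(C)CC[C@@](O[Si](CC)(CC)CC)(C(C)C)[C@H]23 | intermediate
19 | 6β-hydroxy-8β-methoxy-4β-(triethylsilyloxy)carotan-10-one | CO[C@@]1(C)C[C@@H](O)[C@H]2[C@](O[Si](CC)(CC)CC)(C(C)C)CC[C@]2(C)C(=O)C1 | intermediate
20 | angelic acid, (Z)-2-methylbut-2-enoic acid | C/C=C(/C)C(=O)O | starting material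
21 | 6α-angeloyloxy-8β-methoxy-4β-(triethylsilyloxy)carotan-10-one | CO[C@@]1(C)C[C@H](OC(=O)/C(C)=C\C)[C@H]2[C@](O[Si](CC)(CC)CC)(C(C)C)CC[C@]2(C)C(=O)C1 | intermediate
22 | 6α-angeloyloxy-4β-(triethylsilyloxy)carot-8-en-10-one | C/C=C(/C)C(=O)O[C@H]1CC(C)=CC(=O)[C@@]2(C)CC[C@@](O[Si](CC)(CC)CC)(C(C)C)[C@H]12 | intermediate
23 | 6α-angeloyloxy-4β-(triethylsilyloxy)carot-8-en-10α-ol | C/C=C(/C)C(=O)O[C@H]1CC(C)=C[C@@H](O)[C@@]2(C)CC[C@@](O[Si](CC)(CC)CC)(C(C)C)[C@H]12 | intermediate
24 | 6α-angeloyloxycarot-8-ene-4β,10α-diol | C/C=C(/C)C(=O)O[C@H]1CC(C)=C[C@@H](O)[C@@]2(C)CC[C@@](O)(C(C)C)[C@H]12 | intermediate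
25 | 6α-angeloyloxy-8α,9α-epoxycarotane-4β,10α-diol | C/C=C(/C)C(=O)O[C@H]1C[C@@]2(C)O[C@H]2[C@@H](O)[C@@]2(C)CC[C@@](O)(C(C)C)[C@H]12 | target

## Step count and least certain steps

Total: 16 steps. Longest linear sequence: 16 steps, from 2; compounds 1, 3, 16 and 20 enter as reagents.

**Step 10 (key step).** Two things are most likely to go wrong. The strained trans-fused ylide may be intercepted slowly by the 1,1-disubstituted enol ether, so that proton shift from C5 or dimerisation competes. Facial discrimination may also be incomplete, because the α-face, although free of the C1 methyl, is flanked by the C4 isopropyl group. Slow addition and excess alkene address the first problem. The second is covered by a fallback that uses the other adduct instead of discarding it. Starting from 15, any β-face adduct, 6α,9α-epoxy-8-methoxy-4β-(triethylsilyloxy)carotan-10-one F1 (C8 drawn as in 18), would be opened with SmI2 in THF/MeOH to 6α-hydroxy-8-methoxy-4β-(triethylsilyloxy)carotan-10-one F2. This alcohol already has the natural C6 configuration. It would be acylated with retention under Yamaguchi conditions (20, 2,4,6-trichlorobenzoyl chloride, Et3N, toluene, 80 °C), so that this series rejoins the route at 21.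

**Step 12.** The likely failure is elimination in place of substitution: the alkoxyphosphonium group is axial with anti hydrogens on C5 and C7, the carbon is flanked by the substituted C5, and angelate is a weak nucleophile. The fallback separates activation from displacement. Starting from 19, ClCH2SO2Cl and pyridine would give the 6β-chloromethanesulfonate F3, which would be displaced with inversion by cesium angelate (from 20 and Cs2CO3) with 18-crown-6 in toluene at 80 °C, returning to 21.

**Step 14.** Hydride must be delivered syn to the adjacent C1 methyl, so reagent and substrate may be mismatched, with low selectivity or slow reduction. The assignment of the large and small groups of the ketone could also be the reverse of the one assumed. The fallback accepts the substrate's own preference and corrects it. Starting from 22, Luche reduction (NaBH4, CeCl3, MeOH) would give the 10β-alcohol, 6α-angeloyloxy-4β-(triethylsilyloxy)carot-8-en-10β-ol F4. Mitsunobu inversion with chloroacetic acid (PPh3, DIAD) would then give the 10α-chloroacetate F5, in which the nucleophile enters from the same open α-face that the hydride used. Selective methanolysis of the chloroacetate (K2CO3, MeOH, 0 °C) would return to 23.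

**Step 5.** The alkene is shielded by the trimethylsilyl group and by the quaternary C1, so osmylation may be slow, and long exposure to the aqueous medium may begin to cost the primary silyl ether. The fallback removes the silicon first. Starting from 9, N-iodosuccinimide in MeCN at 0 °C would give the 1-iodoethenyl compound F6 by iododesilylation. Pd(PPh3)4/Bu3SnH would reduce it to the vinyl compound F7, and Wacker–Tsuji oxidation (PdCl2, CuCl, O2, DMF/H2O) would give methyl ketone 11.

**Step 1.** Monomeric formaldehyde may polymerise or react sluggishly with the aluminium enolate, and the aldol may lose material by retro-aldol cleavage on work-up, which lowers conversion and diastereoselectivity at C5. The fallback separates the two events. Starting from 1 and 2, the conjugate addition would be run as before (through 4 and 5), and enolate 5 would be trapped with TESOTf as the triethylsilyl enol ether F8. Mukaiyama hydroxymethylation with aqueous formaldehyde and Yb(OTf)3 in THF would then add the C6 carbon anti to the silylvinyl group and return to 6.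

## Further compounds

F1 | step 10 | 6α,9α-epoxy-8-methoxy-4β-(triethylsilyloxy)carotan-10-one (β-face adduct) | CO[C@@]1(C)C[C@@H]2O[C@H]1C(=O)[C@@]3(C)CC[C@@](O[Si](CC)(CC)CC)(C(C)C)[C@H]23
F2 | step 10 | 6α-hydroxy-8-methoxy-4β-(triethylsilyloxy)carotan-10-one | CO[C@@]1(C)C[C@H](O)[C@H]2[C@](O[Si](CC)(CC)CC)(C(C)C)CC[C@]2(C)C(=O)C1
F3 | step 12 | 6β-chloromethanesulfonate of 19 | CO[C@@]1(C)C[C@@H](OS(=O)(=O)CCl)[C@H]2[C@](O[Si](CC)(CC)CC)(C(C)C)CC[C@]2(C)C(=O)C1
F4 | step 14 | 6α-angeloyloxy-4β-(triethylsilyloxy)carot-8-en-10β-ol | C/C=C(/C)C(=O)O[C@H]1CC(C)=C[C@H](O)[C@@]2(C)CC[C@@](O[Si](CC)(CC)CC)(C(C)C)[C@H]12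
F5 | step 14 | 10α-chloroacetate of 23 | C/C=C(/C)C(=O)O[C@H]1CC(C)=C[C@@H](OC(=O)CCl)[C@@]2(C)CC[C@@](O[Si](CC)(CC)CC)(C(C)C)[C@H]12
F6 | step 5 | 1-iodoethenyl analogue of 9 | CC[Si](CC)(CC)OC[C@H]1[C@](O[Si](CC)(CC)CC)(C(C)C)CC[C@]1(C)C(I)=C
F7 | step 5 | vinyl analogue of 9 | CC[Si](CC)(CC)OC[C@H]1[C@](O[Si](CC)(CC)CC)(C(C)C)CC[C@]1(C)C=C
F8 | step 1 | triethylsilyl enol ether of (S)-3-methyl-3-[1-(trimethylsilyl)ethenyl]cyclopentanone | CC[Si](CC)(CC)OC1=C[C@@](C)(C(=C)[Si](C)(C)C)CC1
A1 | alternative 1 | aldol of the conjugate-addition enolate with A2 (trans-2,3-disubstituted cyclopentanone) | O[C@@H](C/C(C)=C\I)[C@H]1C(=O)CC[C@]1(C)C(=C)[Si](C)(C)C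
A2 | alternative 1 | (Z)-4-iodo-3-methylbut-3-enal | O=CC/C(C)=C\I
A3 | alternative 2 | bicyclic diene ester from cyclopropanation–Cope rearrangement | COC(=O)C1=C[C@@H](O[Si](C)(C)C(C)(C)C)[C@@]2(C)CCC3(OCCO3)C2=C(OCC)C1
A4 | alternative 2 | 6-(1-ethoxyethenyl)-7-methyl-1,4-dioxaspiro[4.4]non-6-ene | CCOC(=C)C1=C(C)CCC12OCCO2
A5 | alternative 2 | methyl (E)-4-[(tert-butyldimethylsilyl)oxy]-2-diazobut-3-enoate | COC(=O)C(=[N+]=[N-])/C=C/O[Si](C)(C)C(C)(C)C
A6 | alternative 3 | cis-decalin hydroxy mesylate | CS(=O)(=O)O[C@H]1[C@](O)(C(C)C)CC[C@]2(C)C3(OCCO3)C[C@@H](C)C[C@]12O
A7 | alternative 3 | trans-fused hydroazulenone (hydroxy ketone) | O=C1C[C@H](C)CC2(OCCO2)[C@@]3(C)CC[C@@](O)(C(C)C)[C@H]13
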